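We count electrophile.

| setting | larch | birch |
|---|---|---|
| electrophile | 1.0 mM | 1.0 mM |
| nucleophile | 0.900 mM | 1.80 mM |
| protic impurity | 0.0200 mM | 0.0200 mM |
| time | 8.0 s | 8.0 s |

- part of the electrophile that has reacted at the end, larch
- part of the electrophile that has reacted at the end, birch
- what raising the concentration of nucleophile from its lowest to its highest value here does to the part of the electrophile that has reacted (changes below 5 percentage points count as none) (it rises / no change / it falls)

- in percentages every species weighs as the electrophile in it: one side product counts as two
- run time (larch): 8.0 s

In larch and birch the electrophile reacts with the nucleophile (constant a, 58 L mol⁻¹ s⁻¹) to give target and acid set free, with the target to give side product (constant b, 210 L mol⁻¹ s⁻¹), and with the protic impurity (1900 L mol⁻¹ s⁻¹). Against the charged electrophile the impurity has a half-life of 0.365 s, much shorter than the run, so we deduct its charge at once. With 9.2 × 10⁵ L mol⁻¹, the binding constant times the nucleophile charged is 830 in larch and 1660 in birch, so each target made costs two nucleophile.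

The remaining electrophile then decays with the pseudo-first-order constant λ = aN + bT, where N is free nucleophile and T is target. Our first way holds λ at its starting value aC, where C is the nucleophile charged. We call 464 L mol⁻¹, the constant a times the run time, the reach ρ; the electrophile left after the impurity then shrinks by exp(−ρC). The part reacted comes to 35.5% in larch and 57.5% in birch.

Our second way replaces the electrophile curve by its mean Ē, which that decay puts at 0.801 mM in larch and 0.664 mM in birch. Free nucleophile falls by exp(−2ρĒ), to 47.5% of its charge in larch and 54.0% in birch. Counting target made, target left and side product then gives 37.3% and 61.3%.

The two ways part, and the first one cheats: each target made takes 2a from λ and adds b, and b is larger, so λ climbs early and the held value runs low. Its mean electrophile is therefore too high, which pushes the count of the second way too high. We commit to the middle: 36.4% for larch, 59.4% for birch, a rise of 23 percentage points, above the 5 points that counts.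

The forecast gives 36.8% for larch and 59.8% for birch, each above our middle, with the trend it rises, reasoning that “each acid set free removes one more nucleophile”.

The simulation gives 36.9% for larch and 59.9% for birch, each between our two ways, and the trend it rises by 23 points. The answer for larch has moved by 5 points at 1.07 mM of nucleophile, so with a highest charge under that, against the 0.900 mM of larch, the forecast's trend would have been wrong and the mark no change.

    electrophile + nucleophile → acid set free + target (k1 = 58 L mol⁻¹ s⁻¹)
    electrophile + protic impurity → quenched substrate (k2 = 1900 L mol⁻¹ s⁻¹)
    electrophile + target → side product (k3 = 210 L mol⁻¹ s⁻¹)
    nucleophile + acid set free ⇌ protonated nucleophile, settled at all times (K4 = 9.2 × 10⁵ L mol⁻¹)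

Take the neighbour of birch with 4.5 mM of nucleophile, all else as in birch. By the first way the reach gives an exponent ρC of 2.09, and so a reckoned 87.9% reacted. The simulated flask reaches 89.9%. It ends with 10.1% electrophile and 38.6% side product, and with more target than side product, at 49.3%.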